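**Retrosynthetic overview**
1. The last cut is C8–C9 of the lower triene: a Stille union of the core (E)-vinyl iodide 24 with dienylstannane 10.
2. The strategy rests on the terminal 2-amino-3-hydroxycyclopent-2-enone ring (five carbons, with N on the carbon lying between the C–OH and C=O carbons). This ring is a 5-aminolevulinate folded onto itself, so the amide is made on the open-chain primary amine (9) and the ring C–C bond, from the N-bearing carbon to the ester carbonyl, is closed afterwards by Claisen condensation.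
3. Precursor 9 comes from methyl 5-aminolevulinate and stannyldienoic acid 6 (propargyl alcohol: hydrostannylation, oxidation, Horner–Wadsworth–Emmons, saponification).
4. Core: anilide 17 → quinone monoketal 18 → asymmetric epoxidation (C5/C6) → stannylvinyllithium addition anti to the epoxide (C4) → iodide → ketal removal.
5. Ring order: the six-membered carbocycle comes from the arene, the oxirane is formed in step 11, the cyclopentenone in step 6 on the other fragment, and no ring is formed at the union.

Key step: step 6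

Assumption: N-benzylcinchonidinium chloride is taken to deliver the (1R,6S)-epoxide 19; should the facial sense prove opposite, the pseudoenantiomeric N-benzylcinchoninium chloride is used with no other change.

**Route**

Step 1
Reactants: 1 propargyl alcohol
Product: 2 (E)-3-(tributylstannyl)prop-2-en-1-ol
Conditions: Bu3SnH, AIBN (cat.), neat, 80 °C; chromatography
Reagents that add atoms: tributyltin hydride, CCCC[SnH](CCCC)CCCC
Why: Radical hydrostannylation of the terminal alkyne, in which reversible stannyl-radical addition should favour the (E)-β-stannyl alkene, the minor α- and (Z)-isomers being removed on silica.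

Step 2
Reactants: 2 (E)-3-(tributylstannyl)prop-2-en-1-ol
Product: 3 (E)-3-(tributylstannyl)prop-2-enal
Conditions: MnO2, CH2Cl2, rt
Reagents that add atoms: none
Why: Allylic alcohol oxidation with MnO2 is neutral and should leave the C–Sn bond and the alkene geometry untouched.

Step 3
Reactants: 3 (E)-3-(tributylstannyl)prop-2-enal; 4 triethyl phosphonoacetate
Product: 5 ethyl (2E,4E)-5-(tributylstannyl)penta-2,4-dienoate
Conditions: NaH, THF, 0 °C → rt
Reagents that add atoms: none
Why: Horner–Wadsworth–Emmons olefination with a stabilised phosphonate should give the new C2=C3 bond (E)-selectively under basic conditions that the vinylstannane tolerates.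

Step 4
Reactants: 5 ethyl (2E,4E)-5-(tributylstannyl)penta-2,4-dienoate
Product: 6 (2E,4E)-5-(tributylstannyl)penta-2,4-dienoic acid
Conditions: LiOH·H2O, THF/MeOH/H2O, rt; cold 1 M HCl to pH 4
Reagents that add atoms: lithium hydroxide, [Li+].[OH-]
Why: Ester saponification, with a briefly and only mildly acidic work-up so that the electron-poor dienylstannane is not protodestannylated.

Step 5
Reactants: 6 (2E,4E)-5-(tributylstannyl)penta-2,4-dienoic acid; 7 methyl 5-aminolevulinate hydrochloride
Product: 9 methyl 4-oxo-5-[(2E,4E)-5-(tributylstannyl)penta-2,4-dienamido]pentanoate, via pivalic (2E,4E)-5-(tributylstannyl)penta-2,4-dienoic anhydride 8 (not isolated)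
Conditions: PivCl, Et3N, THF, −20 °C; then 7 in DMF, Et3N (dropwise), −20 → 0 °C
Reagents that add atoms: none
Why: Mixed-anhydride amidation, in which the primary amine is liberated slowly in the presence of the acylating agent so that N-acylation at the unhindered dienoyl carbonyl should outrun self-condensation of the free aminoketone.

Step 6
Reactants: 9 methyl 4-oxo-5-[(2E,4E)-5-(tributylstannyl)penta-2,4-dienamido]pentanoate
Product: 10 (2E,4E)-N-(2-hydroxy-5-oxocyclopent-1-en-1-yl)-5-(tributylstannyl)penta-2,4-dienamide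
Conditions: KOtBu (3 equiv), THF (0.02 M), 0 → 45 °C; then AcOH (4 equiv), 0 °C, pH 4 citrate wash
Reagents that add atoms: none
Why: tert-Butoxide reversibly removes the amide N–H and a proton of the methylene flanked by the ketone and the amide nitrogen; the resulting carbon enolate adds to the ester carbonyl and the tetrahedral intermediate expels methoxide, giving the 2-acylaminocyclopentane-1,3-dione, which is isolated as its enol tautomer 10. The closest known reaction type is the alkoxide-mediated intramolecular Claisen (Dieckmann-type) cyclisation of 4-oxoalkanoate esters to 2-substituted cyclopentane-1,3-diones. The carbocycle closes in a 5-exo-trig attack on the ester with the enolate double bond inside the forming ring (enolendo mode), a strained geometry that is the reason for warming. No stereocentre is formed. The step needs carbon- over nitrogen-acylation: the six-membered N-acyl imide from amidate attack is reopened by the liberated methoxide, whereas the dione is at once and irreversibly deprotonated to its vinylogous carboxylate, so the equilibria should drain to 10; the other ketone enolate has no productive ring size, and high dilution with a non-nucleophilic alkoxide suppresses intermolecular condensation and conjugate addition. The dienyl–tin bond is inert to alkoxide and the quench is kept weakly acidic, as for the carboxylic acid 6.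

Step 7
Reactants: 11 cyclohexanecarbaldehyde; 12 triethyl 4-phosphonocrotonate
Product: 13 ethyl (2E,4E)-5-cyclohexylpenta-2,4-dienoate
Conditions: LiN(SiMe3)2, THF, −78 → 0 °C
Reagents that add atoms: none
Why: Vinylogous Horner–Wadsworth–Emmons olefination of an α-branched aldehyde should give mainly the (2E,4E)-dienoate, any (4Z)-isomer being removed at the acid stage.

Step 8
Reactants: 13 ethyl (2E,4E)-5-cyclohexylpenta-2,4-dienoate
Product: 14 (2E,4E)-5-cyclohexylpenta-2,4-dienoic acid
Conditions: LiOH·H2O, THF/MeOH/H2O, rt; 1 M HCl; recrystallisation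
Reagents that add atoms: lithium hydroxide, [Li+].[OH-]
Why: Ester saponification to a crystalline dienoic acid whose recrystallisation should secure geometric purity.

Step 9
Reactants: 14 (2E,4E)-5-cyclohexylpenta-2,4-dienoic acid; 15 2,5-dimethoxyaniline
Product: 17 (2E,4E)-5-cyclohexyl-N-(2,5-dimethoxyphenyl)penta-2,4-dienamide, via (2E,4E)-5-cyclohexylpenta-2,4-dienoyl chloride 16 (not isolated)
Conditions: (COCl)2, DMF (cat.), CH2Cl2, 0 °C → rt, concentrate; then 15, pyridine, CH2Cl2, 0 °C
Reagents that add atoms: none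
Why: Acid chloride formation followed by Schotten–Baumann-type N-acylation of an electron-rich aniline, which installs the upper chain before the ring is oxidised and so avoids acylating a weakly nucleophilic enaminone later.

Step 10
Reactants: 17 (2E,4E)-5-cyclohexyl-N-(2,5-dimethoxyphenyl)penta-2,4-dienamide
Product: 18 (2E,4E)-5-cyclohexyl-N-(6,6-dimethoxy-3-oxocyclohexa-1,4-dien-1-yl)penta-2,4-dienamide
Conditions: PhI(OAc)2, MeOH, 0 °C → rt; aqueous work-up
Reagents that add atoms: methanol, CO; water, O
Why: Hypervalent-iodine oxidative dearomatisation of a para-dimethoxyarene, in which methanol is captured at the methoxy carbon next to nitrogen and the other oxocarbenium, stabilised as a vinylogous acyliminium, is hydrolysed to the ketone, so the ketal should end up beside the N-bearing carbon.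

Step 11
Reactants: 18 (2E,4E)-5-cyclohexyl-N-(6,6-dimethoxy-3-oxocyclohexa-1,4-dien-1-yl)penta-2,4-dienamide
Product: 19 (2E,4E)-5-cyclohexyl-N-[(1R,6S)-2,2-dimethoxy-5-oxo-7-oxabicyclo[4.1.0]hept-3-en-3-yl]penta-2,4-dienamide
Conditions: t-BuOOH, aq. NaOH, N-benzylcinchonidinium chloride (cat.), toluene, 0 °C → rt; recrystallisation
Reagents that add atoms: tert-butyl hydroperoxide, CC(C)(C)OO
Why: Weitz–Scheffer nucleophilic epoxidation under cinchona phase-transfer catalysis attacks only the unsubstituted enone double bond (the other is a deactivated vinylogous amide), and the two cis epoxide stereocentres are set by the chiral ammonium–peroxide ion pair, with crystallisation expected to raise the enantiopurity.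

Step 12
Reactants: 19 (2E,4E)-5-cyclohexyl-N-[(1R,6S)-2,2-dimethoxy-5-oxo-7-oxabicyclo[4.1.0]hept-3-en-3-yl]penta-2,4-dienamide; 20 (E)-1,2-bis(tributylstannyl)ethene
Product: 22 (2E,4E)-5-cyclohexyl-N-[(1R,5S,6S)-5-hydroxy-2,2-dimethoxy-5-[(E)-2-(tributylstannyl)ethenyl]-7-oxabicyclo[4.1.0]hept-3-en-3-yl]penta-2,4-dienamide, via (E)-2-(tributylstannyl)ethenyllithium 21 (not isolated)
Conditions: 20, n-BuLi, THF, −78 °C; then 19 (21 used at 3 equiv), −78 °C; aq. NH4Cl
Reagents that add atoms: none
Why: Tin–lithium exchange gives the (E)-alkenyllithium with retention, and its 1,2-addition to the ketone (one equivalent being spent on the amide N–H) should occur on the face anti to the epoxide oxygen under substrate control, setting the carbinol centre with the hydroxyl syn to the epoxide.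

Step 13
Reactants: 22 (2E,4E)-5-cyclohexyl-N-[(1R,5S,6S)-5-hydroxy-2,2-dimethoxy-5-[(E)-2-(tributylstannyl)ethenyl]-7-oxabicyclo[4.1.0]hept-3-en-3-yl]penta-2,4-dienamide
Product: 23 (2E,4E)-5-cyclohexyl-N-[(1R,5S,6S)-5-hydroxy-5-[(E)-2-iodoethenyl]-2,2-dimethoxy-7-oxabicyclo[4.1.0]hept-3-en-3-yl]penta-2,4-dienamide
Conditions: I2 (1.05 equiv, titrated), CH2Cl2, −78 → 0 °C
Reagents that add atoms: iodine, II
Why: Iododestannylation is a very fast ipso substitution with retention of the (E) geometry and should outpace any iodination of the enamide or dienamide when iodine is titrated cold.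

Step 14
Reactants: 23 (2E,4E)-5-cyclohexyl-N-[(1R,5S,6S)-5-hydroxy-5-[(E)-2-iodoethenyl]-2,2-dimethoxy-7-oxabicyclo[4.1.0]hept-3-en-3-yl]penta-2,4-dienamide
Product: 24 (2E,4E)-5-cyclohexyl-N-[(1R,5S,6S)-5-hydroxy-5-[(E)-2-iodoethenyl]-2-oxo-7-oxabicyclo[4.1.0]hept-3-en-3-yl]penta-2,4-dienamide
Conditions: montmorillonite K10 clay, wet CH2Cl2, rt
Reagents that add atoms: water, O
Why: Heterogeneous mild-acid ketal hydrolysis reveals the α-amido enone while the acid-stable vinyl iodide, the epoxide and the tertiary allylic alcohol should survive, which is why the tin was exchanged for iodine beforehand.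

Step 15
Reactants: 24 (2E,4E)-5-cyclohexyl-N-[(1R,5S,6S)-5-hydroxy-5-[(E)-2-iodoethenyl]-2-oxo-7-oxabicyclo[4.1.0]hept-3-en-3-yl]penta-2,4-dienamide; 10 (2E,4E)-N-(2-hydroxy-5-oxocyclopent-1-en-1-yl)-5-(tributylstannyl)penta-2,4-dienamide
Product: 25 (2E,4E)-5-cyclohexyl-N-[(1R,5R,6S)-5-hydroxy-5-[(1E,3E,5E)-7-[(2-hydroxy-5-oxocyclopent-1-en-1-yl)amino]-7-oxohepta-1,3,5-trien-1-yl]-2-oxo-7-oxabicyclo[4.1.0]hept-3-en-3-yl]penta-2,4-dienamide
Conditions: PdCl2(MeCN)2 (10 mol%), DMF, rt, dark, argon; 10 (1.2 equiv)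
Reagents that add atoms: none
Why: Stille coupling of an (E)-vinyl iodide with an (E,E)-dienylstannane under ligand-free conditions, where zerovalent palladium formed in situ should join C8 to C9 at room temperature with retention of both alkene geometries, without touching the stereocentres and without protecting groups.

**Compound list**
1 | propargyl alcohol | C#CCO | starting material
2 | (E)-3-(tributylstannyl)prop-2-en-1-ol | OC/C=C/[Sn](CCCC)(CCCC)CCCC | intermediate
3 | (E)-3-(tributylstannyl)prop-2-enal | O=C/C=C/[Sn](CCCC)(CCCC)CCCC | intermediate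
4 | triethyl phosphonoacetate | CCOC(=O)CP(=O)(OCC)OCC | starting material
5 | ethyl (2E,4E)-5-(tributylstannyl)penta-2,4-dienoate | CCOC(=O)/C=C/C=C/[Sn](CCCC)(CCCC)CCCC | intermediate
6 | (2E,4E)-5-(tributylstannyl)penta-2,4-dienoic acid | OC(=O)/C=C/C=C/[Sn](CCCC)(CCCC)CCCC | intermediate
7 | methyl 5-aminolevulinate hydrochloride | COC(=O)CCC(=O)CN.Cl | starting material
8 | pivalic (2E,4E)-5-(tributylstannyl)penta-2,4-dienoic anhydride (formed in the flask) | CC(C)(C)C(=O)OC(=O)/C=C/C=C/[Sn](CCCC)(CCCC)CCCC | intermediate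
9 | methyl 4-oxo-5-[(2E,4E)-5-(tributylstannyl)penta-2,4-dienamido]pentanoate | CCCC[Sn](CCCC)(CCCC)/C=C/C=C/C(=O)NCC(=O)CCC(=O)OC | intermediate
10 | (2E,4E)-N-(2-hydroxy-5-oxocyclopent-1-en-1-yl)-5-(tributylstannyl)penta-2,4-dienamide | CCCC[Sn](CCCC)(CCCC)/C=C/C=C/C(=O)NC1=C(O)CCC1=O | intermediate
11 | cyclohexanecarbaldehyde | O=CC1CCCCC1 | starting material
12 | triethyl 4-phosphonocrotonate (ethyl (E)-4-(diethoxyphosphoryl)but-2-enoate) | CCOC(=O)/C=C/CP(=O)(OCC)OCC | starting material
13 | ethyl (2E,4E)-5-cyclohexylpenta-2,4-dienoate | CCOC(=O)/C=C/C=C/C1CCCCC1 | intermediate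
14 | (2E,4E)-5-cyclohexylpenta-2,4-dienoic acid | OC(=O)/C=C/C=C/C1CCCCC1 | intermediate
15 | 2,5-dimethoxyaniline | COc1ccc(OC)c(N)c1 | starting material
16 | (2E,4E)-5-cyclohexylpenta-2,4-dienoyl chloride (formed in the flask) | ClC(=O)/C=C/C=C/C1CCCCC1 | intermediate
17 | (2E,4E)-5-cyclohexyl-N-(2,5-dimethoxyphenyl)penta-2,4-dienamide | O=C(/C=C/C=C/C1CCCCC1)Nc1cc(OC)ccc1OC | intermediate
18 | (2E,4E)-5-cyclohexyl-N-(6,6-dimethoxy-3-oxocyclohexa-1,4-dien-1-yl)penta-2,4-dienamide | O=C(/C=C/C=C/C1CCCCC1)NC1=CC(=O)C=CC1(OC)OC | intermediate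
19 | (2E,4E)-5-cyclohexyl-N-[(1R,6S)-2,2-dimethoxy-5-oxo-7-oxabicyclo[4.1.0]hept-3-en-3-yl]penta-2,4-dienamide | O=C(/C=C/C=C/C1CCCCC1)NC1=CC(=O)[C@H]2O[C@H]2C1(OC)OC | intermediate
20 | (E)-1,2-bis(tributylstannyl)ethene | CCCC[Sn](CCCC)(CCCC)/C=C/[Sn](CCCC)(CCCC)CCCC | starting material
21 | (E)-2-(tributylstannyl)ethenyllithium (formed in the flask) | [Li]/C=C/[Sn](CCCC)(CCCC)CCCC | intermediate
22 | (2E,4E)-5-cyclohexyl-N-[(1R,5S,6S)-5-hydroxy-2,2-dimethoxy-5-[(E)-2-(tributylstannyl)ethenyl]-7-oxabicyclo[4.1.0]hept-3-en-3-yl]penta-2,4-dienamide (hydroxyl syn to the epoxide oxygen) | O=C(/C=C/C=C/C1CCCCC1)NC1=C[C@](O)(/C=C/[Sn](CCCC)(CCCC)CCCC)[C@H]2O[C@H]2C1(OC)OC | intermediate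
23 | (2E,4E)-5-cyclohexyl-N-[(1R,5S,6S)-5-hydroxy-5-[(E)-2-iodoethenyl]-2,2-dimethoxy-7-oxabicyclo[4.1.0]hept-3-en-3-yl]penta-2,4-dienamide | O=C(/C=C/C=C/C1CCCCC1)NC1=C[C@](O)(/C=C/I)[C@H]2O[C@H]2C1(OC)OC | intermediate
24 | (2E,4E)-5-cyclohexyl-N-[(1R,5S,6S)-5-hydroxy-5-[(E)-2-iodoethenyl]-2-oxo-7-oxabicyclo[4.1.0]hept-3-en-3-yl]penta-2,4-dienamide | O=C(/C=C/C=C/C1CCCCC1)NC1=C[C@](O)(/C=C/I)[C@H]2O[C@H]2C1=O | intermediate
25 | (2E,4E)-5-cyclohexyl-N-[(1R,5R,6S)-5-hydroxy-5-[(1E,3E,5E)-7-[(2-hydroxy-5-oxocyclopent-1-en-1-yl)amino]-7-oxohepta-1,3,5-trien-1-yl]-2-oxo-7-oxabicyclo[4.1.0]hept-3-en-3-yl]penta-2,4-dienamide | O=C(/C=C/C=C/C1CCCCC1)NC1=C[C@](O)(/C=C/C=C/C=C/C(=O)NC2=C(O)CCC2=O)[C@H]2O[C@H]2C1=O | target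

**Step count**
Total: 15 steps. Longest linear sequence: 9 steps (steps 7–14, then step 15).

**Steps most likely to fail**

Step 6 (ring closure). The enolate at the N-bearing methylene may not reach the ester in the strained enolendo geometry before amidate N-acylation with loss of the dienoyl group, or intermolecular condensation, consumes the substrate; the tin may also be lost by protonolysis during acidification. The fallback sets out from anhydride 8 (made from acid 6 as in step 5) and comes back at 10, acylating a preformed ring instead. Cyclopentane-1,3-dione is coupled with benzenediazonium chloride (aniline, NaNO2, HCl, then NaOAc, 0 °C) to give 2-(2-phenylhydrazinylidene)cyclopentane-1,3-dione F1. Hydrogenolysis (H2, Pd/C, HCl, MeOH) gives 2-amino-3-hydroxycyclopent-2-en-1-one hydrochloride F2. F2 is treated with 8 and Et3N in THF/DMF at 0 °C, which should acylate the enol oxygen to give 2-amino-3-oxocyclopent-1-en-1-yl (2E,4E)-5-(tributylstannyl)penta-2,4-dienoate F3. On warming with Et3N and catalytic DMAP, F3 should undergo O→N acyl shift through a five-membered transition state to give 10.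

Step 11 (asymmetric epoxidation). Enantiofacial discrimination by the chiral ion pair may be insufficient, since the acidic enaminone N–H can compete for the ammonium cation, and the material may not upgrade on crystallisation. The fallback sets out from 18 and comes back at 19, replacing asymmetric catalysis by resolution. Achiral epoxidation (t-BuOOH, DBU, CH2Cl2) gives racemic (2E,4E)-5-cyclohexyl-N-(2,2-dimethoxy-5-oxo-7-oxabicyclo[4.1.0]hept-3-en-3-yl)penta-2,4-dienamide F4. Luche reduction (NaBH4, CeCl3·7H2O, MeOH, −78 °C), with hydride delivered anti to the epoxide, gives the racemic syn-epoxy alcohol rac-(1R,5R,6R)-N-(5-hydroxy-2,2-dimethoxy-7-oxabicyclo[4.1.0]hept-3-en-3-yl)-(2E,4E)-5-cyclohexylpenta-2,4-dienamide F5. Lipase-catalysed transesterification (vinyl acetate, immobilised Candida antarctica lipase B or Burkholderia cepacia lipase, chosen by screening) leaves the (1R,5R,6R)-alcohol F6 and removes its antipode as the (1S,5S,6S)-acetate F7. Oxidation of F6 with Dess–Martin periodinane (NaHCO3, CH2Cl2) returns enantiopure 19.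

Step 15 (final coupling). Slow transmetalation may allow protodestannylation of 10 by its own enol proton, and palladium- or base-induced degradation of the unprotected epoxy-enone 24, to outrun cross-coupling. The fallback sets out from 22 and 10 and comes back at 25, reversing the polarity and keeping the ketal on during the coupling. Stannane 10 is iodinated (I2, CH2Cl2, 0 °C) to (2E,4E)-N-(2-hydroxy-5-oxocyclopent-1-en-1-yl)-5-iodopenta-2,4-dienamide F8. F8 is coupled with core stannane 22 (PdCl2(MeCN)2, DMF, rt) to give the dimethyl ketal of the target, (2E,4E)-5-cyclohexyl-N-[(1R,5R,6S)-5-hydroxy-5-[(1E,3E,5E)-7-[(2-hydroxy-5-oxocyclopent-1-en-1-yl)amino]-7-oxohepta-1,3,5-trien-1-yl]-2,2-dimethoxy-7-oxabicyclo[4.1.0]hept-3-en-3-yl]penta-2,4-dienamide F9. Ketal hydrolysis on montmorillonite K10 clay in wet CH2Cl2 gives 25.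

**Further compounds**
F1 | step 6 | 2-(2-phenylhydrazinylidene)cyclopentane-1,3-dione | O=C1CCC(=O)C1=NNc1ccccc1
F2 | step 6 | 2-amino-3-hydroxycyclopent-2-en-1-one hydrochloride | NC1=C(O)CCC1=O.Cl
F3 | step 6 | 2-amino-3-oxocyclopent-1-en-1-yl (2E,4E)-5-(tributylstannyl)penta-2,4-dienoate | NC1=C(OC(=O)/C=C/C=C/[Sn](CCCC)(CCCC)CCCC)CCC1=O
F4 | step 11 | racemic (2E,4E)-5-cyclohexyl-N-(2,2-dimethoxy-5-oxo-7-oxabicyclo[4.1.0]hept-3-en-3-yl)penta-2,4-dienamide (cis-fused epoxide) | O=C(/C=C/C=C/C1CCCCC1)NC1=CC(=O)C2OC2C1(OC)OC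
F5 | step 11 | rac-(2E,4E)-5-cyclohexyl-N-[(1R,5R,6R)-5-hydroxy-2,2-dimethoxy-7-oxabicyclo[4.1.0]hept-3-en-3-yl]penta-2,4-dienamide (racemate, relative configuration shown, hydroxyl syn to the epoxide oxygen) | O=C(/C=C/C=C/C1CCCCC1)NC1=C[C@@H](O)[C@H]2O[C@H]2C1(OC)OC
F6 | step 11 | (2E,4E)-5-cyclohexyl-N-[(1R,5R,6R)-5-hydroxy-2,2-dimethoxy-7-oxabicyclo[4.1.0]hept-3-en-3-yl]penta-2,4-dienamide (single enantiomer) | O=C(/C=C/C=C/C1CCCCC1)NC1=C[C@@H](O)[C@H]2O[C@H]2C1(OC)OC
F7 | step 11 | (1S,5S,6S)-3-[(2E,4E)-5-cyclohexylpenta-2,4-dienamido]-2,2-dimethoxy-7-oxabicyclo[4.1.0]hept-3-en-5-yl acetate | O=C(/C=C/C=C/C1CCCCC1)NC1=C[C@H](OC(C)=O)[C@@H]2O[C@@H]2C1(OC)OC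
F8 | step 15 | (2E,4E)-N-(2-hydroxy-5-oxocyclopent-1-en-1-yl)-5-iodopenta-2,4-dienamide | O=C(/C=C/C=C/I)NC1=C(O)CCC1=O
F9 | step 15 | (2E,4E)-5-cyclohexyl-N-[(1R,5R,6S)-5-hydroxy-5-[(1E,3E,5E)-7-[(2-hydroxy-5-oxocyclopent-1-en-1-yl)amino]-7-oxohepta-1,3,5-trien-1-yl]-2,2-dimethoxy-7-oxabicyclo[4.1.0]hept-3-en-3-yl]penta-2,4-dienamide | O=C(/C=C/C=C/C1CCCCC1)NC1=C[C@](O)(/C=C/C=C/C=C/C(=O)NC2=C(O)CCC2=O)[C@H]2O[C@H]2C1(OC)OC
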